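**Atom labels used below.** Chroman 1 is O1, C2, C3, C4, C4a–C8a (ring A is its benzo ring, ring C its pyran ring). Chroman 2 carries primed locants. Ring B is B1–B6 (B1 on C3). Ring D is D1–D6 (D1 on C4, D2 OMe, D4 OH, D6 on C3').

## Analysis of the target

The target is a bis-isoflavanoid. Chroman 1 carries ring B (2-hydroxy-4,5-dimethoxyphenyl) at C3 and ring D at C4, and ring D carries at the neighbouring carbon D6 the C3' atom of a second 7'-hydroxychroman. There are three stereocentres: C3 (R) and C4 (S), which are trans across ring C, and C3' (R). C3' is separated from the other two by the flat ring D, so it cannot be set by relay and has to be introduced on its own in absolute form. Ring D is a 1,2,3,5-tetrasubstituted benzene whose D1 is flanked by the D2 methoxy group and by the branched C3' substituent on D6, and whose two resorcinol oxygens are differentiated (methyl ether at D2, free phenol at D4). The four free phenols are electron-rich and are best carried masked to the end. C4–H is doubly benzylic, and any carbonyl precursor at C3' has an aryloxy group in the β position, so it can epimerise or open the ring by elimination. The main difficulty is to place two branched sp3 carbons on adjacent carbons of a resorcinol ring with the correct oxygen next to D1. The strategy rests on the observation that the D1(acyl precursor)/D2(OMe)/D4(OH)/D6(alkyl) pattern is exactly what a 1,1-dimethoxy-3-silyloxybutadiene leaves behind when it adds to an alkynyl ketone. Ring D can therefore be assembled around the two crowded bonds instead of being substituted afterwards.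

## Retrosynthetic reasoning

Target 31 is traced back to its tetrabenzyl ether 30. All four phenols then carry the same group, which falls in one hydrogenolysis that touches neither the methyl ethers nor a stereocentre.

In 30 the O1–C2 bond is cut, which leads to phenol alcohol 29 and from there to lactone 28, whose carbonyl carbon becomes C2. The lactone is chosen because C3–H is acidic in it, so the trans arrangement at C3/C4 can be reached by equilibration before reduction fixes C3 for good.

Lactone 28 is cut at C3–C4 and at the O1–acyl bond. C4 is a natural electrophile as the ortho-quinone methide 27, and C3 a natural nucleophile as the enolate of activated arylacetic acid 26 (from acid 25). The forward reaction has to form the C–C bond at a hindered methide carbon and to control the configuration at C4 relative to the existing C3'.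

Quinone methide 27 is released from sulfone 21, which comes from carbinol 20 and this from hydroxy ketone 19. The MOM ether of 18 is removed at the ketone stage, because the carbinol would ionise under acid. Benzyl ether 18 comes from phenol 17, so that the D4 oxygen joins the common protecting scheme.

Benzophenone 17 is the point of the key disconnection. D1–D2 and D5–D6 are cut, which dissolves ring D into ynone 13 and diene 14. What is gained is that both crowded bonds to ring D (D1–carbonyl and D6–C3') already exist in 13 as bonds to an alkyne, where steric demand is lowest, and that the D2/D4 oxygens arrive differentiated. The forward reaction has to deliver one regiochemistry and must not disturb the propargylic C3'.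

Ynone 13 is cut between the carbonyl carbon and the alkyne, giving propargylic alcohol 12 and, behind it, acetylide 11 and aldehyde 10. Acetylide 11 arises from dibromoalkene 9, the one-carbon homologue of aldehyde 8.

Aldehyde 8 goes back through alcohol 7 to acid 6, whose stereocentre is set by asymmetric hydrogenation of chromene acid 5. The acid function is what directs the catalyst, and C3' is created before any sensitive functionality exists.

Acid 5 comes from nitrile 4, the annulation product of salicylaldehyde 2 with acrylonitrile 3. The same aldehyde 2, made from 1, is protected to give 10, so one building block feeds both halves of ynone 13.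

Ring B acid 25 is reached from nitrile 24, the one-carbon homologue of aldehyde 23, which is the benzyl ether of commercial 22.

## Alternatives that were turned down

Alternative 1: Ring D would be bought as an arene and both of its ortho bonds made at once by aryne insertion. The aryne released by fluoride from silyl triflate A2 would insert into the C–C bond of ring A β-keto ester A3: the enolate carbon adds meta to the methoxy group (D6) and the aroyl group migrates to D1, giving keto ester A1.
- For it: the conditions are mild, the methoxy group reliably steers the regiochemistry, and the union is convergent. On mildness it is stronger than a heated cycloaddition at a hindered alkyne.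
- Against it: A1 contains neither ring nor stereocentre of chroman 2. The CH2CO2Me arm would still need a benzylation, a hydroxymethylation with absolute control at C3' and a ring closure, all next to an ortho benzophenone carbonyl that invites intramolecular condensation of the ester enolate. A2 itself needs several steps.
- Comparison: both routes form the D1 and D6 bonds in one step. The chosen route arrives at the benzophenone with chroman 2 complete and C3' set, one benzylation away from the common intermediate, whereas A1 is some six steps short of it.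

Alternative 2: Ring C would be the strategic ring. Ortho-quinone methide A5 (the same species as 27) would be attacked at C4 by a chiral azolium or ammonium enolate of arylacetic acid 25, and the phenoxide would then acylate, giving trans lactone A4 (the same compound as 28).
- For it: one catalytic step forms C3–C4, closes the lactone and sets both contiguous stereocentres under reagent control. On this point it is as strong as anything available, and the chosen route uses the same reaction as step 19.
- Against it: as a lead strategy it leaves the harder problem open, namely how ring D with its D6–C3' bond, its stereocentre and its differentiated oxygens is reached. On a preformed resorcinol this would need an sp2–sp3 coupling at a hindered position, or hydrogenation of a 3-aryl-2H-chromene carrying a di-ortho-substituted aryl group, plus an acylation between two substituents.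
- Comparison: there is no difference in how ring C is made. The chosen strategy supplies what this one lacks, a defined construction of ring D and of C3', and places the main risk in one cycloaddition instead of two unsolved operations.

Alternative 3: Ring B would be made last by Dötz benzannulation. The zerovalent chromium carbene complex A7 would take up the ethynyl group of chroman A8 and one CO, forming B1–B2, B2–B3 and B5–B6 and giving phenol A6.
- For it: the B2 hydroxyl is placed next to C3 by the mechanism and arrives unprotected, and the regiochemistry with a terminal alkyne is dependable. On these two points it is stronger than carrying a benzyl group on ring B.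
- Against it: A8 already contains ring D, C3' and the trans C3/C4 pair with an ethynyl group at C3, so every hard problem of the target is still to be solved, and without the epimerisable lactone that corrects C3. The metal is used stoichiometrically on the most advanced intermediate, the alkoxyvinyl carbene is labile, and A6 is an oxidisable hydroquinone monoether.
- Comparison: it builds the one ring that can be bought as aldehyde 22. The chosen strategy spends its annulation on ring D, which cannot be bought in substituted form, and adds no heavy-metal step.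

Key step: step 11

Assumption: the absolute sense of induction of Ru(OAc)2[(R)-H8-BINAP] in step 4 is assigned by analogy with simpler substrates; if a first run shows the opposite sense, the mirror-image catalyst is used and nothing else changes. In step 19 the HyperBTM enantiomer that leads to 28 is assigned by a first run.
Assumption: diene 14 is taken as a purchased reagent.

## Route

Step 1
Reactants: 1 2,4-dihydroxybenzaldehyde
Product: 2 4-(benzyloxy)-2-hydroxybenzaldehyde
Conditions: BnBr (1.05 equiv), NaHCO3, MeCN, 80 °C
Reagents that add atoms: benzyl bromide, BrCc1ccccc1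
Why: Williamson etherification; the 2-hydroxyl is hydrogen-bonded to the aldehyde and is not deprotonated by the weak base, so only the more acidic 4-hydroxyl should react.

Step 2
Reactants: 2 4-(benzyloxy)-2-hydroxybenzaldehyde; 3 acrylonitrile
Product: 4 7-(benzyloxy)-2H-chromene-3-carbonitrile
Conditions: DABCO (0.3 equiv), acrylonitrile (neat, excess), 85 °C
Reagents that add atoms: none
Why: Amine-mediated Baylis–Hillman/oxa-Michael annulation of a salicylaldehyde with an acrylic acceptor, ending in dehydration to the 2H-chromene; the reaction is standard for alkoxy-substituted salicylaldehydes.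

Step 3
Reactants: 4 7-(benzyloxy)-2H-chromene-3-carbonitrile
Product: 5 7-(benzyloxy)-2H-chromene-3-carboxylic acid
Conditions: NaOH (10% aq.), EtOH, reflux; then HCl to pH 2
Reagents that add atoms: sodium hydroxide, [Na+].[OH-]; water, O
Why: Alkaline nitrile hydrolysis; the benzyl ether and the chromene double bond are stable to hydroxide.

Step 4
Reactants: 5 7-(benzyloxy)-2H-chromene-3-carboxylic acid
Product: 6 (3S)-7-(benzyloxy)chroman-3-carboxylic acid
Conditions: Ru(OAc)2[(R)-H8-BINAP] (1 mol%), H2 (20 atm), MeOH, 25 °C
Reagents that add atoms: none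
Why: Carboxylate-directed asymmetric hydrogenation of a trisubstituted acrylic acid; the substrate binds ruthenium as its carboxylate and the biaryl diphosphine selects the alkene face, which sets C3'. The homogeneous catalyst should leave the benzyl ether alone, and the acid can be recrystallised to raise its enantiomeric purity.

Step 5
Reactants: 6 (3S)-7-(benzyloxy)chroman-3-carboxylic acid
Product: 7 [(3R)-7-(benzyloxy)chroman-3-yl]methanol
Conditions: BH3·THF, THF, 0 °C to rt; then MeOH
Reagents that add atoms: none
Why: Borane reduction of a carboxylic acid through its acyloxyborane; no enolisable carbonyl species is exposed to base, so C3' is not at risk (the descriptor changes only through CIP priorities).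

Step 6
Reactants: 7 [(3R)-7-(benzyloxy)chroman-3-yl]methanol
Product: 8 (3S)-7-(benzyloxy)chroman-3-carbaldehyde
Conditions: Dess–Martin periodinane, CH2Cl2, 0 °C to rt; used crude
Reagents that add atoms: none
Why: Dess–Martin oxidation is non-basic and fast; the aldehyde has an α-stereocentre and a β-aryloxy group and is therefore carried on at once without chromatography.

Step 7
Reactants: 8 (3S)-7-(benzyloxy)chroman-3-carbaldehyde
Product: 9 (3R)-7-(benzyloxy)-3-(2,2-dibromoethenyl)chroman
Conditions: CBr4, PPh3, Zn dust, CH2Cl2, rt (ylide preformed); then 8, 0 °C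
Reagents that add atoms: carbon tetrabromide, BrC(Br)(Br)Br
Why: First stage of the Corey–Fuchs alkyne synthesis, a Wittig-type olefination with a non-basic ylide; it is preferred here to a diazophosphonate with carbonate in methanol because it does not enolise the aldehyde.

Step 8
Reactants: 2 4-(benzyloxy)-2-hydroxybenzaldehyde
Product: 10 4-(benzyloxy)-2-(methoxymethoxy)benzaldehyde
Conditions: MOMCl, iPr2NEt, CH2Cl2, 0 °C to rt
Reagents that add atoms: chloromethyl methyl ether, COCCl
Why: Acetal protection of the phenol; it keeps the ring A oxygen from quenching the acetylide and, later, from adding to the ynone, and it can be removed without touching benzyl ethers.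

Step 9
Reactants: 9 (3R)-7-(benzyloxy)-3-(2,2-dibromoethenyl)chroman; 10 4-(benzyloxy)-2-(methoxymethoxy)benzaldehyde
Product: 12 1-[4-(benzyloxy)-2-(methoxymethoxy)phenyl]-3-[(3R)-7-(benzyloxy)chroman-3-yl]prop-2-yn-1-ol (both carbinol epimers), via lithium acetylide 11 (not isolated)
Conditions: n-BuLi (2.1 equiv), THF, −78 °C; then 10, −78 to 0 °C; aq. NH4Cl
Reagents that add atoms: none
Why: Second stage of the Corey–Fuchs sequence (bromine–lithium exchange, Fritsch–Buttenberg–Wiechell rearrangement, deprotonation) gives the acetylide, which adds to the aldehyde; the new carbinol centre is oxidised away in the next step, so its configuration does not matter.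

Step 10
Reactants: 12 the propargylic alcohol
Product: 13 1-[4-(benzyloxy)-2-(methoxymethoxy)phenyl]-3-[(3R)-7-(benzyloxy)chroman-3-yl]prop-2-yn-1-one
Conditions: MnO2 (activated, excess), CH2Cl2, rt
Reagents that add atoms: none
Why: Manganese dioxide oxidises the benzylic and propargylic alcohol selectively under neutral conditions, so the propargylic C3' hydrogen is not exposed to base.

Step 11
Reactants: 13 the ynone; 14 1,1-dimethoxy-3-(trimethylsilyloxy)buta-1,3-diene
Product: 17 [4-(benzyloxy)-2-(methoxymethoxy)phenyl]{2-[(3R)-7-(benzyloxy)chroman-3-yl]-4-hydroxy-6-methoxyphenyl}methanone, via cycloadduct 15 (not isolated), via aryl silyl ether 16 (not isolated)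
Conditions: 14 (3 equiv), PhMe, 110 °C, sealed tube; then K2CO3 (cat.), MeOH, rt
Reagents that add atoms: none
Why: The electron-rich diene 14 and the electron-poor alkyne of 13 should combine in a thermal, strongly asynchronous [4+2] cycloaddition: the unsubstituted CH2 terminus of 14, which carries the largest HOMO coefficient, bonds to the alkyne carbon β to the carbonyl (the one bearing C3'), and the ketene acetal carbon bonds to the α-carbon, giving cyclohexa-1,4-diene 15. Loss of methanol from the ketal carbon and the ring CH2 of 15 is driven by aromatisation and gives silyl ether 16, which carbonate in methanol cleaves to phenol 17. The closest known reaction type is the Diels–Alder benzannulation of 1,1-dialkoxy-3-silyloxybutadienes with alkynyl esters and ketones to 4-hydroxy-2-alkoxybenzoyl compounds. Ring D is closed by intermolecular cycloaddition, D5–D6 and D1–D2 being formed in the same operation, not by cyclisation of a chain. No stereocentre is created, and C3' should be kept because the cycloaddition is run without acid or base and its hydrogen is only propargylic. The selectivity needed is regiochemical (methoxy next to the acyl-bearing D1, hydroxyl para to it), and it follows from matching the nucleophilic diene terminus with the β-carbon of the ynone; the MOM group keeps the ring A oxygen from adding to the ynone.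

Step 12
Reactants: 17 the D4 phenol
Product: 18 {4-(benzyloxy)-2-[(3R)-7-(benzyloxy)chroman-3-yl]-6-methoxyphenyl}[4-(benzyloxy)-2-(methoxymethoxy)phenyl]methanone
Conditions: BnBr, K2CO3, DMF, rt
Reagents that add atoms: benzyl bromide, BrCc1ccccc1
Why: Williamson etherification of the only free phenol, which is acidified by the para carbonyl group; the MOM ether is stable to carbonate.

Step 13
Reactants: 18 the MOM-protected benzophenone
Product: 19 {4-(benzyloxy)-2-[(3R)-7-(benzyloxy)chroman-3-yl]-6-methoxyphenyl}[4-(benzyloxy)-2-hydroxyphenyl]methanone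
Conditions: HCl (3 M aq., cat.), MeOH/THF, 50 °C
Reagents that add atoms: none
Why: Acid-catalysed acetal exchange removes the MOM group while benzyl and methyl ethers stay; it is done at the ketone stage because the later carbinol would ionise under acid.

Step 14
Reactants: 19 the 2-hydroxybenzophenone
Product: 20 5-(benzyloxy)-2-[{4-(benzyloxy)-2-[(3R)-7-(benzyloxy)chroman-3-yl]-6-methoxyphenyl}(hydroxy)methyl]phenol (both carbinol epimers)
Conditions: LiAlH4, THF, 0 °C; aq. Rochelle salt
Reagents that add atoms: none
Why: Hydride reduction of the hindered, deactivated diaryl ketone; the aprotic solvent and low temperature hold the aluminate back from eliminating to a quinone methide and being reduced further.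

Step 15
Reactants: 20 the hydroxy carbinol
Product: 21 5-(benzyloxy)-2-[{4-(benzyloxy)-2-[(3R)-7-(benzyloxy)chroman-3-yl]-6-methoxyphenyl}(4-methylbenzenesulfonyl)methyl]phenol (both epimers)
Conditions: p-TolSO2H (1.5 equiv), CH2Cl2, rt
Reagents that add atoms: p-toluenesulfinic acid, Cc1ccc(cc1)S(=O)O
Why: SN1 substitution: the sulfinic acid ionises the doubly activated benzhydrol and the sulfinate captures the cation at sulfur; 2-(sulfonylmethyl)phenols are the standard bench-stable precursors of ortho-quinone methides.

Step 16
Reactants: 22 2-hydroxy-4,5-dimethoxybenzaldehyde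
Product: 23 2-(benzyloxy)-4,5-dimethoxybenzaldehyde
Conditions: BnBr, K2CO3, DMF, 60 °C
Reagents that add atoms: benzyl bromide, BrCc1ccccc1
Why: Williamson etherification; the stronger base and warming overcome the hydrogen bond to the aldehyde.

Step 17
Reactants: 23 2-(benzyloxy)-4,5-dimethoxybenzaldehyde
Product: 24 [2-(benzyloxy)-4,5-dimethoxyphenyl]acetonitrile
Conditions: TosMIC, t-BuOK, DME, −40 °C; then MeOH, reflux
Reagents that add atoms: p-toluenesulfonylmethyl isocyanide, Cc1ccc(cc1)S(=O)(=O)C[N+]#[C-]
Why: Van Leusen reductive cyanation: addition and cyclisation give a 4-tosyloxazoline that opens to an N-formyl tosyl enamine; methanolysis and loss of sulfinate leave the homologous nitrile.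

Step 18
Reactants: 24 [2-(benzyloxy)-4,5-dimethoxyphenyl]acetonitrile
Product: 25 [2-(benzyloxy)-4,5-dimethoxyphenyl]acetic acid
Conditions: NaOH, EtOH/H2O, reflux; then HCl
Reagents that add atoms: sodium hydroxide, [Na+].[OH-]; water, O
Why: Alkaline nitrile hydrolysis; aryl ethers are inert to it.

Step 19
Reactants: 21 the sulfone; 25 [2-(benzyloxy)-4,5-dimethoxyphenyl]acetic acid
Product: 28 (3R,4S)-7-(benzyloxy)-3-[2-(benzyloxy)-4,5-dimethoxyphenyl]-4-{4-(benzyloxy)-2-[(3R)-7-(benzyloxy)chroman-3-yl]-6-methoxyphenyl}-3,4-dihydro-2H-chromen-2-one, via mixed anhydride 26 (not isolated), via ortho-quinone methide 27 (not isolated)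
Conditions: 25, t-BuCOCl, iPr2NEt, CH2Cl2, 0 °C; then 21, HyperBTM (10 mol%, the enantiomer that gives 28), Cs2CO3, 0 °C to rt; then DBU (0.2 equiv), rt
Reagents that add atoms: none
Why: Isothiourea-catalysed Michael addition–lactonisation (formal [4+2] annulation): acyl transfer from 26 to the catalyst and deprotonation give a planar (Z)-ammonium enolate, carbonate releases 27 from the sulfone, the enolate adds to the methide carbon (C3–C4), and the phenoxide acylates to close the lactone and free the catalyst. The catalyst shields one enolate face and thereby fixes the approach to 27 that sets C4; C3 is acidic in the lactone and is brought to the trans arrangement by DBU, while C3' is not touched.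

Step 20
Reactants: 28 the trans lactone
Product: 29 5-(benzyloxy)-2-[(1S,2R)-2-[2-(benzyloxy)-4,5-dimethoxyphenyl]-1-{4-(benzyloxy)-2-[(3R)-7-(benzyloxy)chroman-3-yl]-6-methoxyphenyl}-3-hydroxypropyl]phenol
Conditions: LiAlH4, THF, 0 °C
Reagents that add atoms: none
Why: Hydride reduction of the aryl lactone to the phenol and primary alcohol; the reactive aryl ester is consumed quickly at low temperature, which should leave no time for epimerisation at C3.

Step 21
Reactants: 29 the phenol alcohol
Product: 30 (3R,4S)-7-(benzyloxy)-3-[2-(benzyloxy)-4,5-dimethoxyphenyl]-4-{4-(benzyloxy)-2-[(3R)-7-(benzyloxy)chroman-3-yl]-6-methoxyphenyl}chroman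
Conditions: PPh3, DIAD, THF, 0 °C to rt
Reagents that add atoms: none
Why: Intramolecular Mitsunobu etherification: the only free phenol displaces the activated primary alcohol and closes ring C (O1–C2) in a 6-exo-tet mode; no stereocentre is involved.

Step 22
Reactants: 30 the tetrabenzyl ether
Product: 31 (3R,4S)-3-(2-hydroxy-4,5-dimethoxyphenyl)-4-{4-hydroxy-2-[(3R)-7-hydroxychroman-3-yl]-6-methoxyphenyl}chroman-7-ol (CNP0266829.1)
Conditions: H2 (1 atm), 10% Pd/C, EtOAc/MeOH, rt
Reagents that add atoms: none
Why: Hydrogenolysis of four benzyl aryl ethers; the chroman C–O bonds are not benzylic and the C4–aryl bonds are C–C bonds, so nothing else should be cleaved.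

## Compound list

1 | 2,4-dihydroxybenzaldehyde | O=Cc1ccc(O)cc1O | starting material
2 | 4-(benzyloxy)-2-hydroxybenzaldehyde | O=Cc1ccc(OCc2ccccc2)cc1O | intermediate
3 | acrylonitrile | C=CC#N | starting material
4 | 7-(benzyloxy)-2H-chromene-3-carbonitrile | N#CC1=Cc2ccc(OCc3ccccc3)cc2OC1 | intermediate
5 | 7-(benzyloxy)-2H-chromene-3-carboxylic acid | OC(=O)C1=Cc2ccc(OCc3ccccc3)cc2OC1 | intermediate
6 | (3S)-7-(benzyloxy)chroman-3-carboxylic acid | OC(=O)[C@@H]1COc2cc(OCc3ccccc3)ccc2C1 | intermediate
7 | [(3R)-7-(benzyloxy)chroman-3-yl]methanol | OC[C@@H]1COc2cc(OCc3ccccc3)ccc2C1 | intermediate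
8 | (3S)-7-(benzyloxy)chroman-3-carbaldehyde | O=C[C@@H]1COc2cc(OCc3ccccc3)ccc2C1 | intermediate
9 | (3R)-7-(benzyloxy)-3-(2,2-dibromoethenyl)chroman | BrC(Br)=C[C@@H]1COc2cc(OCc3ccccc3)ccc2C1 | intermediate
10 | 4-(benzyloxy)-2-(methoxymethoxy)benzaldehyde | COCOc1cc(OCc2ccccc2)ccc1C=O | intermediate
11 | lithium [(3R)-7-(benzyloxy)chroman-3-yl]acetylide | [Li]C#C[C@@H]1COc2cc(OCc3ccccc3)ccc2C1 | intermediate (not isolated)
12 | 1-[4-(benzyloxy)-2-(methoxymethoxy)phenyl]-3-[(3R)-7-(benzyloxy)chroman-3-yl]prop-2-yn-1-ol (both carbinol epimers) | COCOc1cc(OCc2ccccc2)ccc1C(O)C#C[C@@H]1COc2cc(OCc3ccccc3)ccc2C1 | intermediate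
13 | 1-[4-(benzyloxy)-2-(methoxymethoxy)phenyl]-3-[(3R)-7-(benzyloxy)chroman-3-yl]prop-2-yn-1-one | O=C(C#C[C@@H]1COc2cc(OCc3ccccc3)ccc2C1)c1ccc(OCc2ccccc2)cc1OCOC | intermediate
14 | 1,1-dimethoxy-3-(trimethylsilyloxy)buta-1,3-diene | COC(OC)=CC(=C)O[Si](C)(C)C | starting material
15 | [4-(benzyloxy)-2-(methoxymethoxy)phenyl]{2-[(3R)-7-(benzyloxy)chroman-3-yl]-6,6-dimethoxy-4-(trimethylsilyloxy)cyclohexa-1,4-dien-1-yl}methanone | COCOc1cc(OCc2ccccc2)ccc1C(=O)C1=C(CC(O[Si](C)(C)C)=CC1(OC)OC)[C@@H]1COc2cc(OCc3ccccc3)ccc2C1 | intermediate (not isolated)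
16 | [4-(benzyloxy)-2-(methoxymethoxy)phenyl]{2-[(3R)-7-(benzyloxy)chroman-3-yl]-6-methoxy-4-(trimethylsilyloxy)phenyl}methanone | COCOc1cc(OCc2ccccc2)ccc1C(=O)c1c(OC)cc(O[Si](C)(C)C)cc1[C@@H]1COc2cc(OCc3ccccc3)ccc2C1 | intermediate (not isolated)
17 | [4-(benzyloxy)-2-(methoxymethoxy)phenyl]{2-[(3R)-7-(benzyloxy)chroman-3-yl]-4-hydroxy-6-methoxyphenyl}methanone | COCOc1cc(OCc2ccccc2)ccc1C(=O)c1c(OC)cc(O)cc1[C@@H]1COc2cc(OCc3ccccc3)ccc2C1 | intermediate
18 | {4-(benzyloxy)-2-[(3R)-7-(benzyloxy)chroman-3-yl]-6-methoxyphenyl}[4-(benzyloxy)-2-(methoxymethoxy)phenyl]methanone | COCOc1cc(OCc2ccccc2)ccc1C(=O)c1c(OC)cc(OCc2ccccc2)cc1[C@@H]1COc2cc(OCc3ccccc3)ccc2C1 | intermediate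
19 | {4-(benzyloxy)-2-[(3R)-7-(benzyloxy)chroman-3-yl]-6-methoxyphenyl}[4-(benzyloxy)-2-hydroxyphenyl]methanone | Oc1cc(OCc2ccccc2)ccc1C(=O)c1c(OC)cc(OCc2ccccc2)cc1[C@@H]1COc2cc(OCc3ccccc3)ccc2C1 | intermediate
20 | 5-(benzyloxy)-2-[{4-(benzyloxy)-2-[(3R)-7-(benzyloxy)chroman-3-yl]-6-methoxyphenyl}(hydroxy)methyl]phenol (both carbinol epimers) | Oc1cc(OCc2ccccc2)ccc1C(O)c1c(OC)cc(OCc2ccccc2)cc1[C@@H]1COc2cc(OCc3ccccc3)ccc2C1 | intermediate
21 | 5-(benzyloxy)-2-[{4-(benzyloxy)-2-[(3R)-7-(benzyloxy)chroman-3-yl]-6-methoxyphenyl}(4-methylbenzenesulfonyl)methyl]phenol (both epimers) | Cc1ccc(cc1)S(=O)(=O)C(c1ccc(OCc2ccccc2)cc1O)c1c(OC)cc(OCc2ccccc2)cc1[C@@H]1COc2cc(OCc3ccccc3)ccc2C1 | intermediate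
22 | 2-hydroxy-4,5-dimethoxybenzaldehyde | COc1cc(O)c(C=O)cc1OC | starting material
23 | 2-(benzyloxy)-4,5-dimethoxybenzaldehyde | COc1cc(OCc2ccccc2)c(C=O)cc1OC | intermediate
24 | [2-(benzyloxy)-4,5-dimethoxyphenyl]acetonitrile | COc1cc(OCc2ccccc2)c(CC#N)cc1OC | intermediate
25 | [2-(benzyloxy)-4,5-dimethoxyphenyl]acetic acid | COc1cc(OCc2ccccc2)c(CC(=O)O)cc1OC | intermediate
26 | [2-(benzyloxy)-4,5-dimethoxyphenyl]acetic 2,2-dimethylpropanoic anhydride | COc1cc(OCc2ccccc2)c(CC(=O)OC(=O)C(C)(C)C)cc1OC | intermediate (not isolated)
27 | 3-(benzyloxy)-6-[{4-(benzyloxy)-2-[(3R)-7-(benzyloxy)chroman-3-yl]-6-methoxyphenyl}methylidene]cyclohexa-2,4-dien-1-one | O=C1C=C(OCc2ccccc2)C=CC1=Cc1c(OC)cc(OCc2ccccc2)cc1[C@@H]1COc2cc(OCc3ccccc3)ccc2C1 | intermediate (not isolated)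
28 | (3R,4S)-7-(benzyloxy)-3-[2-(benzyloxy)-4,5-dimethoxyphenyl]-4-{4-(benzyloxy)-2-[(3R)-7-(benzyloxy)chroman-3-yl]-6-methoxyphenyl}-3,4-dihydro-2H-chromen-2-one | COc1cc(OCc4ccccc4)c([C@@H]2C(=O)Oc3cc(OCc4ccccc4)ccc3[C@H]2c2c(OC)cc(OCc4ccccc4)cc2[C@@H]2COc3cc(OCc4ccccc4)ccc3C2)cc1OC | intermediate
29 | 5-(benzyloxy)-2-[(1S,2R)-2-[2-(benzyloxy)-4,5-dimethoxyphenyl]-1-{4-(benzyloxy)-2-[(3R)-7-(benzyloxy)chroman-3-yl]-6-methoxyphenyl}-3-hydroxypropyl]phenol | COc1cc(OCc4ccccc4)c([C@H](CO)[C@@H](c2ccc(OCc4ccccc4)cc2O)c2c(OC)cc(OCc4ccccc4)cc2[C@@H]2COc3cc(OCc4ccccc4)ccc3C2)cc1OC | intermediate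
30 | (3R,4S)-7-(benzyloxy)-3-[2-(benzyloxy)-4,5-dimethoxyphenyl]-4-{4-(benzyloxy)-2-[(3R)-7-(benzyloxy)chroman-3-yl]-6-methoxyphenyl}chroman | COc1cc(OCc4ccccc4)c([C@@H]2COc3cc(OCc4ccccc4)ccc3[C@H]2c2c(OC)cc(OCc4ccccc4)cc2[C@@H]2COc3cc(OCc4ccccc4)ccc3C2)cc1OC | intermediate
31 | (3R,4S)-3-(2-hydroxy-4,5-dimethoxyphenyl)-4-{4-hydroxy-2-[(3R)-7-hydroxychroman-3-yl]-6-methoxyphenyl}chroman-7-ol | COc1cc(O)c([C@@H]2COc3cc(O)ccc3[C@H]2c2c(OC)cc(O)cc2[C@@H]2COc3cc(O)ccc3C2)cc1OC | target

## Step count and least certain steps

Total: 22 steps. Longest linear sequence: 18 steps (1 to 31 through steps 1–7, 9–15 and 19–22). Steps 8 and 16–18 lie on side branches.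

Step 11 (key step). The cycloaddition may be too slow at the alkyne carbon that carries the secondary C3' substituent, so that diene 14 decomposes or oligomerises first. A competing [2+2] addition of the ketene acetal may divert material. Adventitious water may hydrolyse the ketal of 15 before methanol is lost, which removes the D2 methyl group. Long heating may isomerise the ynone to an allenyl ketone and erode C3'.
Fallback, from 9 back to 18: the cycloaddition is moved to the alkynyl ester, the substrate class with the closest precedent and the smaller acyl group, and ring A is attached afterwards. Dibromoalkene 9 with n-BuLi and then methyl chloroformate would give methyl 3-[(3R)-7-(benzyloxy)chroman-3-yl]prop-2-ynoate F1. Heating F1 with 14 would give, through the cyclohexadiene cycloadduct F2 and the aryl silyl ether F3, methyl 2-[(3R)-7-(benzyloxy)chroman-3-yl]-4-hydroxy-6-methoxybenzoate F4, which is benzylated to methyl 4-(benzyloxy)-2-[(3R)-7-(benzyloxy)chroman-3-yl]-6-methoxybenzoate F5. 4-(Benzyloxy)-1-bromo-2-(methoxymethoxy)benzene F6, made by methoxymethylation of purchased 5-(benzyloxy)-2-bromophenol F7, is converted by bromine–lithium exchange into [4-(benzyloxy)-2-(methoxymethoxy)phenyl]lithium F8. F8 should add once to the hindered ester F5, since the di-ortho-substituted ketone resists a second addition, and give ketone 18.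

Step 19. Both faces of the methide carbon of 27 are crowded by the ortho substituents of ring D, so C–C bond formation may be slow. In that case 27 may dimerise or be recaptured by sulfinate, the phenol of 21 may be O-acylated before it ionises, and the enolate may self-condense. The existing C3' centre may oppose the catalyst and lower the facial selectivity.
Fallback, from 25 and 21 back to 28: reagent control is moved from a catalyst to a stoichiometric auxiliary. Acid 25 is converted (pivaloyl chloride, then lithiated (4R)-4-benzyl-1,3-oxazolidin-2-one) into (4R)-4-benzyl-3-{[2-(benzyloxy)-4,5-dimethoxyphenyl]acetyl}-1,3-oxazolidin-2-one F9. Its sodium enolate (NaHMDS, THF, −78 °C), with a second equivalent of base to release 27 from 21, should give the Michael adduct (4R)-4-benzyl-3-[(2R,3S)-2-[2-(benzyloxy)-4,5-dimethoxyphenyl]-3-[4-(benzyloxy)-2-hydroxyphenyl]-3-{4-(benzyloxy)-2-[(3R)-7-(benzyloxy)chroman-3-yl]-6-methoxyphenyl}propanoyl]-1,3-oxazolidin-2-one F10. The phenoxide of F10 closes onto the imide carbonyl with loss of the auxiliary and gives 28 after equilibration at C3. Because C3' is fixed, any wrong C4 isomer is a diastereomer and can be removed by chromatography.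

Step 4. The alkene is part of a cinnamate-type system in a ring, and face selection may be incomplete, which would leave C3' with insufficient enantiomeric purity for everything that follows.
Fallback, from 5 back to 6: asymmetric catalysis is replaced by resolution. Hydrogenation of 5 with [Ir(cod)(PCy3)(py)]PF6 and H2 in CH2Cl2 would give racemic 7-(benzyloxy)chroman-3-carboxylic acid F11. Crystallisation with 1-phenylethylamine of the appropriate hand would give the salt 1-phenylethylammonium (3S)-7-(benzyloxy)chroman-3-carboxylate F12, from which acid liberates 6.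

Step 7 (together with step 6). Aldehyde 8 may lose configuration at C3' by enolisation or by reversible β-elimination of the aryloxide (ring opening and reclosure) during oxidation, handling or olefination.
Fallback, from 6 back to 12: the aldehyde is avoided and the alkyne is built at the acid oxidation level. Acid 6 is converted into (3S)-7-(benzyloxy)-N-methoxy-N-methylchroman-3-carboxamide F13, and MeMgBr gives 1-[(3S)-7-(benzyloxy)chroman-3-yl]ethanone F14. Kinetic deprotonation at the methyl group (LDA, −78 °C) and diethyl chlorophosphate give diethyl 1-[(3S)-7-(benzyloxy)chroman-3-yl]ethenyl phosphate F15, and further LDA eliminates it to (3R)-7-(benzyloxy)-3-ethynylchroman F16. n-BuLi converts F16 into acetylide 11, which adds to 10 to give 12.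

## Further compounds

F1 | step 11 | methyl 3-[(3R)-7-(benzyloxy)chroman-3-yl]prop-2-ynoate | COC(=O)C#C[C@@H]1COc2cc(OCc3ccccc3)ccc2C1
F2 | step 11 | methyl 2-[(3R)-7-(benzyloxy)chroman-3-yl]-6,6-dimethoxy-4-(trimethylsilyloxy)cyclohexa-1,4-diene-1-carboxylate | COC(=O)C1=C(CC(O[Si](C)(C)C)=CC1(OC)OC)[C@@H]1COc2cc(OCc3ccccc3)ccc2C1
F3 | step 11 | methyl 2-[(3R)-7-(benzyloxy)chroman-3-yl]-6-methoxy-4-(trimethylsilyloxy)benzoate | COC(=O)c1c(OC)cc(O[Si](C)(C)C)cc1[C@@H]1COc2cc(OCc3ccccc3)ccc2C1
F4 | step 11 | methyl 2-[(3R)-7-(benzyloxy)chroman-3-yl]-4-hydroxy-6-methoxybenzoate | COC(=O)c1c(OC)cc(O)cc1[C@@H]1COc2cc(OCc3ccccc3)ccc2C1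
F5 | step 11 | methyl 4-(benzyloxy)-2-[(3R)-7-(benzyloxy)chroman-3-yl]-6-methoxybenzoate | COC(=O)c1c(OC)cc(OCc2ccccc2)cc1[C@@H]1COc2cc(OCc3ccccc3)ccc2C1
F6 | step 11 | 4-(benzyloxy)-1-bromo-2-(methoxymethoxy)benzene | COCOc1cc(OCc2ccccc2)ccc1Br
F7 | step 11 | 5-(benzyloxy)-2-bromophenol | Oc1cc(OCc2ccccc2)ccc1Br
F8 | step 11 | [4-(benzyloxy)-2-(methoxymethoxy)phenyl]lithium | [Li]c1ccc(OCc2ccccc2)cc1OCOC
F9 | step 19 | (4R)-4-benzyl-3-{[2-(benzyloxy)-4,5-dimethoxyphenyl]acetyl}-1,3-oxazolidin-2-one | COc1cc(OCc2ccccc2)c(CC(=O)N2[C@H](Cc3ccccc3)COC2=O)cc1OC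
F10 | step 19 | (4R)-4-benzyl-3-[(2R,3S)-2-[2-(benzyloxy)-4,5-dimethoxyphenyl]-3-[4-(benzyloxy)-2-hydroxyphenyl]-3-{4-(benzyloxy)-2-[(3R)-7-(benzyloxy)chroman-3-yl]-6-methoxyphenyl}propanoyl]-1,3-oxazolidin-2-one | COc1cc(OCc4ccccc4)c([C@H](C(=O)N5[C@H](Cc6ccccc6)COC5=O)[C@@H](c2ccc(OCc4ccccc4)cc2O)c2c(OC)cc(OCc4ccccc4)cc2[C@@H]2COc3cc(OCc4ccccc4)ccc3C2)cc1OC
F11 | step 4 | racemic 7-(benzyloxy)chroman-3-carboxylic acid | OC(=O)C1COc2cc(OCc3ccccc3)ccc2C1
F12 | step 4 | 1-phenylethylammonium (3S)-7-(benzyloxy)chroman-3-carboxylate (one amine enantiomer, its stereocentre left unspecified in the SMILES) | CC([NH3+])c1ccccc1.[O-]C(=O)[C@@H]1COc2cc(OCc3ccccc3)ccc2C1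
F13 | step 7 | (3S)-7-(benzyloxy)-N-methoxy-N-methylchroman-3-carboxamide | CON(C)C(=O)[C@@H]1COc2cc(OCc3ccccc3)ccc2C1
F14 | step 7 | 1-[(3S)-7-(benzyloxy)chroman-3-yl]ethanone | CC(=O)[C@@H]1COc2cc(OCc3ccccc3)ccc2C1
F15 | step 7 | diethyl 1-[(3S)-7-(benzyloxy)chroman-3-yl]ethenyl phosphate | C=C(OP(=O)(OCC)OCC)[C@@H]1COc2cc(OCc3ccccc3)ccc2C1
F16 | step 7 | (3R)-7-(benzyloxy)-3-ethynylchroman | C#C[C@@H]1COc2cc(OCc3ccccc3)ccc2C1
A1 | alternative 1 | methyl 2-{2-[4-(benzyloxy)-2-(methoxymethoxy)benzoyl]-5-(benzyloxy)-3-methoxyphenyl}acetate | COC(=O)Cc1cc(OCc2ccccc2)cc(OC)c1C(=O)c1ccc(OCc2ccccc2)cc1OCOC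
A2 | alternative 1 | 5-(benzyloxy)-3-methoxy-2-(trimethylsilyl)phenyl trifluoromethanesulfonate | COc1cc(OCc2ccccc2)cc(OS(=O)(=O)C(F)(F)F)c1[Si](C)(C)C
A3 | alternative 1 | methyl 3-[4-(benzyloxy)-2-(methoxymethoxy)phenyl]-3-oxopropanoate | COC(=O)CC(=O)c1ccc(OCc2ccccc2)cc1OCOC
A4 | alternative 2 | (3R,4S)-7-(benzyloxy)-3-[2-(benzyloxy)-4,5-dimethoxyphenyl]-4-{4-(benzyloxy)-2-[(3R)-7-(benzyloxy)chroman-3-yl]-6-methoxyphenyl}-3,4-dihydro-2H-chromen-2-one | COc1cc(OCc4ccccc4)c([C@@H]2C(=O)Oc3cc(OCc4ccccc4)ccc3[C@H]2c2c(OC)cc(OCc4ccccc4)cc2[C@@H]2COc3cc(OCc4ccccc4)ccc3C2)cc1OC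
A5 | alternative 2 | 3-(benzyloxy)-6-[{4-(benzyloxy)-2-[(3R)-7-(benzyloxy)chroman-3-yl]-6-methoxyphenyl}methylidene]cyclohexa-2,4-dien-1-one | O=C1C=C(OCc2ccccc2)C=CC1=Cc1c(OC)cc(OCc2ccccc2)cc1[C@@H]1COc2cc(OCc3ccccc3)ccc2C1
A6 | alternative 3 | 2-[(3R,4S)-7-(benzyloxy)-4-{4-(benzyloxy)-2-[(3R)-7-(benzyloxy)chroman-3-yl]-6-methoxyphenyl}chroman-3-yl]-4,5-dimethoxyphenol | COc1cc(O)c([C@@H]2COc3cc(OCc4ccccc4)ccc3[C@H]2c2c(OC)cc(OCc4ccccc4)cc2[C@@H]2COc3cc(OCc4ccccc4)ccc3C2)cc1OC
A7 | alternative 3 | pentacarbonyl[methoxy(1-methoxyethenyl)methylidene]chromium | COC(=C)C(OC)=[Cr](=C=O)(=C=O)(=C=O)(=C=O)=C=O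
A8 | alternative 3 | (3R,4S)-7-(benzyloxy)-4-{4-(benzyloxy)-2-[(3R)-7-(benzyloxy)chroman-3-yl]-6-methoxyphenyl}-3-ethynylchroman | C#C[C@@H]1COc2cc(OCc3ccccc3)ccc2[C@H]1c1c(OC)cc(OCc2ccccc2)cc1[C@@H]1COc2cc(OCc3ccccc3)ccc2C1
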